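The plan rests on breaking the dioxane ring at C8–O4' (neolignan labels: C7 = ArCH–O, C8 = ring CH carrying the CH2OH arm C9, O3' and O4' = ring oxygens on C7 and C8). In the target, O4' and the C9 hydroxyl sit on neighbouring carbons, the signature of a C8–C9 oxirane that an aryloxide has opened at its inner carbon. The key step does this intramolecularly: it makes C8–O4', closes the dioxane ring, inverts C8 and releases C9–OH at once. Its precursor is a 4-hydroxybenzaldehyde whose O3' already bears C7 (S) with the (2R)-oxirane attached; it comes from a Sharpless epoxy alcohol through an inverting phenol opening at C7.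

Key step: step 9

Remark on the chemistry: the target is the trans-(7S,8S) compound, (2S,3S) in benzodioxine numbering; since C7 and C8 are each inverted once on the way, it requires the (2R,3R)-epoxy alcohol and therefore the D-(−)-tartrate in step 4.

Step 1
Reactants: 1 syringaldehyde (4-hydroxy-3,5-dimethoxybenzaldehyde)
Product: 2 3,5-dimethoxy-4-(triisopropylsilyloxy)benzaldehyde
Conditions: i-Pr3SiCl, imidazole, DMAP (cat.), DMF, rt to 40 °C
Reagents that add atoms: triisopropylsilyl chloride, CC(C)[Si](Cl)(C(C)C)C(C)C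
Why: O-silylation of a phenol (silyl ether formation); the bulky silyl group between two methoxy groups should survive the later hydride, titanium and carbonate steps and come off with fluoride at the end.

Step 2
Reactants: 2 3,5-dimethoxy-4-(triisopropylsilyloxy)benzaldehyde; 3 triethyl phosphonoacetate
Product: 4 ethyl (E)-3-[3,5-dimethoxy-4-(triisopropylsilyloxy)phenyl]prop-2-enoate
Conditions: NaH, THF, 0 °C to rt
Reagents that add atoms: none
Why: Horner–Wadsworth–Emmons olefination of a non-enolisable aryl aldehyde with a stabilised phosphonate anion should give the (E)-cinnamate.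

Step 3
Reactants: 4 ethyl (E)-3-[3,5-dimethoxy-4-(triisopropylsilyloxy)phenyl]prop-2-enoate
Product: 5 (E)-3-[3,5-dimethoxy-4-(triisopropylsilyloxy)phenyl]prop-2-en-1-ol
Conditions: i-Bu2AlH (2.5 equiv), CH2Cl2, −78 °C; aq. potassium sodium tartrate work-up
Reagents that add atoms: none
Why: 1,2-reduction of a conjugated ester by an aluminium hydride at low temperature should stop at the allylic alcohol and leave the alkene geometry and the aryl silyl ether untouched.

Step 4
Reactants: 5 (E)-3-[3,5-dimethoxy-4-(triisopropylsilyloxy)phenyl]prop-2-en-1-ol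
Product: 6 [(2R,3R)-3-[3,5-dimethoxy-4-(triisopropylsilyloxy)phenyl]oxiran-2-yl]methanol
Conditions: Ti(OiPr)4 (10 mol%), D-(−)-diisopropyl tartrate (12 mol%), t-BuOOH (2 equiv, anhydrous), 4 Å molecular sieves, CH2Cl2, −20 °C; non-acidic work-up
Reagents that add atoms: tert-butyl hydroperoxide, CC(C)(C)OO
Why: Sharpless asymmetric epoxidation: allylic alkoxide and hydroperoxide are bound to the titanium tartrate catalyst, and the D-(−)-tartrate directs oxygen to the alkene face that gives the (2R,3R)-epoxy alcohol (the L-(+)-tartrate gives (2S,3S) with (E)-3-aryl allylic alcohols), so that C7 (R) and C8 (R) are set together under reagent control, while catalytic titanium, sieves and low temperature spare the acid-sensitive benzylic oxirane.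

Step 5
Reactants: 7 3,4-dihydroxybenzaldehyde; 8 allyl bromide
Product: 9 4-(allyloxy)-3-hydroxybenzaldehyde
Conditions: NaHCO3, NaI (cat.), DMF, 40 °C
Reagents that add atoms: none
Why: Williamson ether synthesis under a weak base: hydrogencarbonate ionises only the 4-OH, which is conjugated with the formyl group and therefore the more acidic, so that allylation should go to O4' and leave O3'–H free.

Step 6
Reactants: 6 [(2R,3R)-3-[3,5-dimethoxy-4-(triisopropylsilyloxy)phenyl]oxiran-2-yl]methanol; 9 4-(allyloxy)-3-hydroxybenzaldehyde (2 equiv)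
Product: 10 4-(allyloxy)-3-{[(1S,2R)-1-[3,5-dimethoxy-4-(triisopropylsilyloxy)phenyl]-2,3-dihydroxypropyl]oxy}benzaldehyde
Conditions: Ti(OiPr)4 (1.5 equiv), toluene, rt to 40 °C
Reagents that add atoms: none
Why: Titanium-mediated C3-selective opening of a 2,3-epoxy alcohol (SN2): the epoxy alkoxide binds to titanium, which activates the oxirane and steers the phenol O3'–H to the benzylic C7 from the side opposite to the epoxide oxygen, so that C7 is inverted (R to S) and C8 keeps its configuration.

Step 7
Reactants: 10 4-(allyloxy)-3-{[(1S,2R)-1-[3,5-dimethoxy-4-(triisopropylsilyloxy)phenyl]-2,3-dihydroxypropyl]oxy}benzaldehyde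
Product: 12 4-(allyloxy)-3-{(S)-[3,5-dimethoxy-4-(triisopropylsilyloxy)phenyl][(2R)-oxiran-2-yl]methoxy}benzaldehyde, via primary tosylate 11 (not isolated)
Conditions: TsCl (1.05 equiv), Et3N, Bu2SnO (2 mol%), CH2Cl2, 0 °C to rt; then K2CO3, MeOH, 0 °C to rt
Reagents that add atoms: none
Why: Selective sulfonylation followed by a Williamson-type 3-exo-tet closure: the tin acetal directs tosylation to the primary C9 hydroxyl, and carbonate then lets the C8 oxygen displace the tosylate at C9, so that no bond to C8 is broken and C8 stays R.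

Step 8
Reactants: 12 4-(allyloxy)-3-{(S)-[3,5-dimethoxy-4-(triisopropylsilyloxy)phenyl][(2R)-oxiran-2-yl]methoxy}benzaldehyde
Product: 13 4-hydroxy-3-{(S)-[3,5-dimethoxy-4-(triisopropylsilyloxy)phenyl][(2R)-oxiran-2-yl]methoxy}benzaldehyde
Conditions: Pd(PPh3)4 (3 mol%), N-methylaniline (3 equiv), THF, rt
Reagents that add atoms: none
Why: Tsuji–Trost deallylation: zerovalent palladium ionises the allyl aryl ether (the 4-formylphenoxide is a good leaving group) and N-methylaniline captures the π-allyl complex; this weak base leaves the phenol protonated, so that the oxirane, the aldehyde and the silyl ether should be carried unchanged into step 9.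

Step 9
Reactants: 13 4-hydroxy-3-{(S)-[3,5-dimethoxy-4-(triisopropylsilyloxy)phenyl][(2R)-oxiran-2-yl]methoxy}benzaldehyde
Product: 14 (2S,3S)-3-[3,5-dimethoxy-4-(triisopropylsilyloxy)phenyl]-2-(hydroxymethyl)-2,3-dihydro-1,4-benzodioxine-6-carbaldehyde
Conditions: K2CO3 (0.3 equiv), DMF, 50 °C
Reagents that add atoms: none
Why: Carbonate ionises the O4' phenol (acidified by the para formyl group) and the phenoxide attacks C8 of the oxirane in an intramolecular SN2 reaction from the side opposite to the C8–O bond; the C9 alkoxide set free is protonated by the next phenol, so that a substoichiometric amount of base suffices. The closest known reaction type is the base-mediated cyclisation of 2-(oxiranylmethoxy)phenols to 2-hydroxymethyl-1,4-benzodioxanes. The dioxane ring closes in the 6-exo-tet mode, the breaking C8–O bond lying outside the new ring. The new C8 configuration (S) results from inversion of the (R)-oxirane carbon and is therefore controlled by the substrate, ultimately by the Sharpless epoxide; C7 is a spectator, and its erythro relationship to C8 becomes the trans arrangement of aryl and CH2OH. The step needs 6-exo attack at C8 over 7-endo attack at C9 and over intermolecular opening, which the short O4'–C4'–C3'–O3'–C7 tether secures by aligning the phenoxide with the C8–O bond only, while the choice between O3' and O4' was settled earlier by keeping O4' allylated until step 8.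

Step 10
Reactants: 14 (2S,3S)-3-[3,5-dimethoxy-4-(triisopropylsilyloxy)phenyl]-2-(hydroxymethyl)-2,3-dihydro-1,4-benzodioxine-6-carbaldehyde; 15 (triphenylphosphoranylidene)acetaldehyde (1.3 equiv)
Product: 16 (E)-3-[(2S,3S)-3-[3,5-dimethoxy-4-(triisopropylsilyloxy)phenyl]-2-(hydroxymethyl)-2,3-dihydro-1,4-benzodioxin-6-yl]prop-2-enal
Conditions: toluene, 80 °C
Reagents that add atoms: none
Why: Wittig olefination with a formyl-stabilised ylide: reversible addition under thermodynamic control should give the (E)-enal, the free CH2OH and the silyl ether are inert to the neutral ylide, and a small excess limits a second olefination of the less electrophilic product.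

Step 11
Reactants: 16 (E)-3-[(2S,3S)-3-[3,5-dimethoxy-4-(triisopropylsilyloxy)phenyl]-2-(hydroxymethyl)-2,3-dihydro-1,4-benzodioxin-6-yl]prop-2-enal
Product: 17 (E)-3-[(2S,3S)-3-(4-hydroxy-3,5-dimethoxyphenyl)-2-(hydroxymethyl)-2,3-dihydro-1,4-benzodioxin-6-yl]prop-2-enal (CNP0211211.1)
Conditions: Bu4NF (1.1 equiv), AcOH (1.1 equiv), THF, 0 °C
Reagents that add atoms: none
Why: Fluoride-induced desilylation of the aryl silyl ether (Si–F bond formation); acetic acid buffers the liberated phenoxide, so that the enal, the benzylic C7–O3' bond and both stereocentres should stay untouched.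

Compound list
1 | syringaldehyde (4-hydroxy-3,5-dimethoxybenzaldehyde) | COc1cc(C=O)cc(OC)c1O | starting material
2 | 3,5-dimethoxy-4-(triisopropylsilyloxy)benzaldehyde | COc1cc(C=O)cc(OC)c1O[Si](C(C)C)(C(C)C)C(C)C | intermediate
3 | triethyl phosphonoacetate | CCOC(=O)CP(=O)(OCC)OCC | starting material
4 | ethyl (E)-3-[3,5-dimethoxy-4-(triisopropylsilyloxy)phenyl]prop-2-enoate | CCOC(=O)/C=C/c1cc(OC)c(O[Si](C(C)C)(C(C)C)C(C)C)c(OC)c1 | intermediate
5 | (E)-3-[3,5-dimethoxy-4-(triisopropylsilyloxy)phenyl]prop-2-en-1-ol | OC/C=C/c1cc(OC)c(O[Si](C(C)C)(C(C)C)C(C)C)c(OC)c1 | intermediate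
6 | [(2R,3R)-3-[3,5-dimethoxy-4-(triisopropylsilyloxy)phenyl]oxiran-2-yl]methanol | OC[C@H]1O[C@@H]1c2cc(OC)c(O[Si](C(C)C)(C(C)C)C(C)C)c(OC)c2 | intermediate
7 | 3,4-dihydroxybenzaldehyde | O=Cc1ccc(O)c(O)c1 | starting material
8 | allyl bromide | C=CCBr | starting material
9 | 4-(allyloxy)-3-hydroxybenzaldehyde | O=Cc1ccc(OCC=C)c(O)c1 | intermediate
10 | 4-(allyloxy)-3-{[(1S,2R)-1-[3,5-dimethoxy-4-(triisopropylsilyloxy)phenyl]-2,3-dihydroxypropyl]oxy}benzaldehyde | COc1cc([C@H](Oc2cc(C=O)ccc2OCC=C)[C@H](O)CO)cc(OC)c1O[Si](C(C)C)(C(C)C)C(C)C | intermediate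
11 | (2R,3S)-3-[2-(allyloxy)-5-formylphenoxy]-3-[3,5-dimethoxy-4-(triisopropylsilyloxy)phenyl]-2-hydroxypropyl 4-methylbenzenesulfonate | COc1cc([C@H](Oc2cc(C=O)ccc2OCC=C)[C@H](O)COS(=O)(=O)c2ccc(C)cc2)cc(OC)c1O[Si](C(C)C)(C(C)C)C(C)C | intermediate
12 | 4-(allyloxy)-3-{(S)-[3,5-dimethoxy-4-(triisopropylsilyloxy)phenyl][(2R)-oxiran-2-yl]methoxy}benzaldehyde | COc1cc([C@H](Oc2cc(C=O)ccc2OCC=C)[C@H]2CO2)cc(OC)c1O[Si](C(C)C)(C(C)C)C(C)C | intermediate
13 | 4-hydroxy-3-{(S)-[3,5-dimethoxy-4-(triisopropylsilyloxy)phenyl][(2R)-oxiran-2-yl]methoxy}benzaldehyde | COc1cc([C@H](Oc2cc(C=O)ccc2O)[C@H]2CO2)cc(OC)c1O[Si](C(C)C)(C(C)C)C(C)C | intermediate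
14 | (2S,3S)-3-[3,5-dimethoxy-4-(triisopropylsilyloxy)phenyl]-2-(hydroxymethyl)-2,3-dihydro-1,4-benzodioxine-6-carbaldehyde | COc1cc([C@@H]2Oc3cc(C=O)ccc3O[C@H]2CO)cc(OC)c1O[Si](C(C)C)(C(C)C)C(C)C | intermediate
15 | (triphenylphosphoranylidene)acetaldehyde | O=CC=P(c1ccccc1)(c1ccccc1)c1ccccc1 | starting material
16 | (E)-3-[(2S,3S)-3-[3,5-dimethoxy-4-(triisopropylsilyloxy)phenyl]-2-(hydroxymethyl)-2,3-dihydro-1,4-benzodioxin-6-yl]prop-2-enal | COc1cc([C@@H]2Oc3cc(/C=C/C=O)ccc3O[C@H]2CO)cc(OC)c1O[Si](C(C)C)(C(C)C)C(C)C | intermediate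
17 | (E)-3-[(2S,3S)-3-(4-hydroxy-3,5-dimethoxyphenyl)-2-(hydroxymethyl)-2,3-dihydro-1,4-benzodioxin-6-yl]prop-2-enal | COc1cc([C@@H]2Oc3cc(/C=C/C=O)ccc3O[C@H]2CO)cc(OC)c1O | target

Total step count: 11. Longest linear sequence: 10 steps (steps 1–4 and 6–11, from syringaldehyde 1).

Steps most likely to fail

Step 9 (key step). What may go wrong: the phenoxide may attack the unhindered C9 (7-endo) or a second molecule instead of C8. The carbonate may also strip the silyl group, after which the free syringyl phenoxide can break the C7–O3' bond through a quinone methide. The fallback replaces the epoxide opening by a dehydrative closure with the same inversion at C8; it sets out from diol 10 and comes back at 14. Silylation of the primary hydroxyl (t-BuMe2SiCl, imidazole, CH2Cl2, 0 °C) should give the C9 tert-butyldimethylsilyl ether F1. Deallylation as in step 8 then gives the hydroxy phenol F2. An intramolecular Mitsunobu reaction (PPh3, diisopropyl azodicarboxylate, THF, 0 °C to rt) lets O4' displace the activated C8 hydroxyl with inversion and should give the silylated benzodioxane F3. Aqueous acetic acid in THF removes only the alkyl silyl ether and delivers 14.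

Step 6. What may go wrong: partial ionisation of the electron-rich benzylic C7–O bond on the Lewis acid, so that the phenol adds with incomplete inversion and the erythro relationship is eroded; C8 is not affected. The fallback replaces kinetic control of C7 by thermodynamic control; it sets out from 14, carried on together with its C7 epimer, and comes back at 17. Desilylation (Bu4NF, AcOH, THF) gives the cis phenol F4 alongside the trans phenol F5. K2CO3 in DMF at 60 °C should open the C7–O3' bond of the free para-phenoxide reversibly to a quinone methide, and reclosure should funnel F4 into the more stable diequatorial F5, whose C8 was never touched. Wittig reaction of F5 with 15 (THF, 60 °C) then gives 17.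

Step 10. What may go wrong: slow reaction of the electron-rich aldehyde and a second olefination of the product enal (over-homologation to the dienal). The fallback uses ester homologation and redox adjustment; it sets out from 14 and comes back at 16. Horner–Wadsworth–Emmons reaction with 3 (LiCl, DBU, MeCN) should give the ethyl (E)-cinnamate F6. i-Bu2AlH (CH2Cl2, −78 °C) reduces it to the allylic alcohol F7. MnO2 in CH2Cl2 should oxidise only the cinnamyl hydroxyl, leave the saturated CH2OH and give 16.

Further compounds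
F1 | step 9 | 4-(allyloxy)-3-{[(1S,2R)-3-(tert-butyldimethylsilyloxy)-1-[3,5-dimethoxy-4-(triisopropylsilyloxy)phenyl]-2-hydroxypropyl]oxy}benzaldehyde | COc1cc([C@H](Oc2cc(C=O)ccc2OCC=C)[C@H](O)CO[Si](C)(C)C(C)(C)C)cc(OC)c1O[Si](C(C)C)(C(C)C)C(C)C
F2 | step 9 | 3-{[(1S,2R)-3-(tert-butyldimethylsilyloxy)-1-[3,5-dimethoxy-4-(triisopropylsilyloxy)phenyl]-2-hydroxypropyl]oxy}-4-hydroxybenzaldehyde | COc1cc([C@H](Oc2cc(C=O)ccc2O)[C@H](O)CO[Si](C)(C)C(C)(C)C)cc(OC)c1O[Si](C(C)C)(C(C)C)C(C)C
F3 | step 9 | (2S,3S)-2-[(tert-butyldimethylsilyloxy)methyl]-3-[3,5-dimethoxy-4-(triisopropylsilyloxy)phenyl]-2,3-dihydro-1,4-benzodioxine-6-carbaldehyde | COc1cc([C@@H]2Oc3cc(C=O)ccc3O[C@H]2CO[Si](C)(C)C(C)(C)C)cc(OC)c1O[Si](C(C)C)(C(C)C)C(C)C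
F4 | step 6 | (2S,3R)-3-(4-hydroxy-3,5-dimethoxyphenyl)-2-(hydroxymethyl)-2,3-dihydro-1,4-benzodioxine-6-carbaldehyde | COc1cc([C@H]2Oc3cc(C=O)ccc3O[C@H]2CO)cc(OC)c1O
F5 | step 6 | (2S,3S)-3-(4-hydroxy-3,5-dimethoxyphenyl)-2-(hydroxymethyl)-2,3-dihydro-1,4-benzodioxine-6-carbaldehyde | COc1cc([C@@H]2Oc3cc(C=O)ccc3O[C@H]2CO)cc(OC)c1O
F6 | step 10 | ethyl (E)-3-[(2S,3S)-3-[3,5-dimethoxy-4-(triisopropylsilyloxy)phenyl]-2-(hydroxymethyl)-2,3-dihydro-1,4-benzodioxin-6-yl]prop-2-enoate | COc1cc([C@@H]2Oc3cc(/C=C/C(=O)OCC)ccc3O[C@H]2CO)cc(OC)c1O[Si](C(C)C)(C(C)C)C(C)C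
F7 | step 10 | (E)-3-[(2S,3S)-3-[3,5-dimethoxy-4-(triisopropylsilyloxy)phenyl]-2-(hydroxymethyl)-2,3-dihydro-1,4-benzodioxin-6-yl]prop-2-en-1-ol | COc1cc([C@@H]2Oc3cc(/C=C/CO)ccc3O[C@H]2CO)cc(OC)c1O[Si](C(C)C)(C(C)C)C(C)C
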